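The route rests on disconnecting ring A'' of the flavone half and not the congested C6–C8'' biaryl bond. Because C8'' lies between the oxygen-bearing carbons C7'' and C8a'', ring A'' can be grown onto an unhindered aryl–alkyne bond: Danheiser benzannulation of an aryl siloxyalkyne with 3-ethoxycyclobutenone forms C8''–C8a'' and C6''–C7'', closes ring A'' and issues O1'', O7'' and O5'' as free phenol, silyl ether and ethyl ether in one operation. The precursor is the triisopropylsilyl ynol ether of a 4-benzyloxy-2,6-bis(methoxymethoxy)phenyl group, whose para oxygen later becomes O1 of the flavanone. Both pyranone rings are then built from salicylaldehydes through ynones under acid-free conditions, and C2 is set by asymmetric conjugate arylation.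

Key step: step 6

Assumption: the target carries no descriptor for the C6–C8'' axis, so only C2 is controlled (2S) and atropisomers about that axis are not differentiated; 3-ethoxycyclobut-2-en-1-one and [4-(methoxymethoxy)phenyl]boronic acid are taken as catalogue compounds.

Step 1
Reactants: 1 4-hydroxybenzaldehyde
Product: 2 4-(methoxymethoxy)benzaldehyde
Conditions: MOMCl, i-Pr2NEt, CH2Cl2, 0 → 23 °C
Reagents that add atoms: chloromethyl methyl ether, COCCl
Why: Base-mediated O-alkylation of the acidic para-formyl phenol with the α-chloro ether (Williamson-type acetal formation) is fast, and the methoxymethyl ether tolerates the carbonate, organolithium and rhodium conditions that follow.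

Step 2
Reactants: 2 4-(methoxymethoxy)benzaldehyde
Product: 3 1-ethynyl-4-(methoxymethoxy)benzene
Conditions: dimethyl (1-diazo-2-oxopropyl)phosphonate, K2CO3, MeOH, 23 °C
Reagents that add atoms: dimethyl (1-diazo-2-oxopropyl)phosphonate, COP(=O)(OC)C(=[N+]=[N-])C(C)=O
Why: The Ohira–Bestmann variant of the Seyferth–Gilbert homologation turns a non-enolisable aryl aldehyde into the terminal alkyne under mild carbonate conditions that leave the acetal untouched.

Step 3
Reactants: 4 methyl 2,4,6-trihydroxybenzoate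
Product: 5 methyl 4-(benzyloxy)-2,6-dihydroxybenzoate
Conditions: BnOH, PPh3, DIAD, THF, 0 → 23 °C
Reagents that add atoms: benzyl alcohol, OCc1ccccc1
Why: Mitsunobu etherification selects O4 because it is the most acidic hydroxyl, is unhindered and is not hydrogen-bonded to the ester, while the neutral redox conditions avoid the C-benzylation to which phloroglucinol anions are prone.

Step 4
Reactants: 5 methyl 4-(benzyloxy)-2,6-dihydroxybenzoate
Product: 6 methyl 4-(benzyloxy)-2,6-bis(methoxymethoxy)benzoate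
Conditions: NaH, MOMCl, THF/DMF, 0 → 23 °C
Reagents that add atoms: chloromethyl methyl ether, COCCl
Why: Double Williamson-type alkylation of the sodium phenoxides overrides the hydrogen bonds to the ester and installs base-stable acetals on the two oxygens that will flank the biaryl axis.

Step 5
Reactants: 6 methyl 4-(benzyloxy)-2,6-bis(methoxymethoxy)benzoate
Product: 9 [4-(benzyloxy)-2,6-bis(methoxymethoxy)phenyl]ethynyl triisopropylsilyl ether, via lithium dibromoenolate 7 (not isolated), via lithium ynolate 8 (not isolated)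
Conditions: CH2Br2, lithium 2,2,6,6-tetramethylpiperidide, THF, −78 °C; LiN(SiMe3)2; n-BuLi, −78 → 0 °C; TIPSOTf, −78 → 0 °C; chromatography on Et3N-deactivated silica
Reagents that add atoms: dibromomethane, BrCBr; triisopropylsilyl trifluoromethanesulfonate, CC(C)[Si](OS(=O)(=O)C(F)(F)F)(C(C)C)C(C)C
Why: In the Kowalski ester homologation dibromomethyllithium adds to the ester, the derived dibromoenolate 7 undergoes bromine–lithium exchange and carbenoid rearrangement with aryl migration to ynolate 8, and the bulky silyl triflate captures 8 on oxygen to give the stable triisopropylsilyl ynol ether.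

Step 6
Reactants: 9 [4-(benzyloxy)-2,6-bis(methoxymethoxy)phenyl]ethynyl triisopropylsilyl ether; 10 3-ethoxycyclobut-2-en-1-one
Product: 15 2-[4-(benzyloxy)-2,6-bis(methoxymethoxy)phenyl]-5-ethoxy-3-(triisopropylsilyloxy)phenol, via vinylketene 11 (not isolated), via vinylcyclobutenone 12 (not isolated), via dienylketene 13 (not isolated), via cyclohexadienone 14 (not isolated)
Conditions: 9 (1.0 equiv), 10 (1.5 equiv, in portions), toluene, 80 → 100 °C, argon
Reagents that add atoms: none
Why: Thermal four-electron electrocyclic opening of 10 gives vinylketene 11, whose carbonyl carbon (future C8a'') is attacked by the aryl-bearing, nucleophilic carbon of ynol ether 9 in a ketene–alkyne (2+2) cycloaddition that forms C8''–C8a'' and C6''–C7''. Vinylcyclobutenone 12 then reopens to dienylketene 13, and ring A'' closes by a thermally allowed disrotatory six-electron electrocyclisation that joins C4a'' to C8a'', after which cyclohexadienone 14 tautomerises to phenol 15. The closest known reaction type is the Danheiser benzannulation of cyclobutenones with trialkylsilyl ynol ethers to monoprotected resorcinols. No stereocentre survives, because the only sp3 carbon formed (in 12) becomes aromatic and the C6–C8'' axis still carries two identical methoxymethoxy groups on one side. The step needs regioselectivity in the (2+2) event, which the polarisation of the ynol ether secures by making the aryl-bearing carbon the nucleophile, so that the aryl group ends between the new hydroxyl and the siloxy carbon. The bulky triisopropylsilyl group suppresses oxygen-to-carbon silyl migration and the acetal and benzyl ethers are inert to heat, so O1'', O7'' and O5'' emerge as hydroxyl, silyl ether and ethyl ether.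

Step 7
Reactants: 15 2-[4-(benzyloxy)-2,6-bis(methoxymethoxy)phenyl]-5-ethoxy-3-(triisopropylsilyloxy)phenol
Product: 16 3-[4-(benzyloxy)-2,6-bis(methoxymethoxy)phenyl]-6-ethoxy-2-hydroxy-4-(triisopropylsilyloxy)benzaldehyde
Conditions: MgCl2, Et3N, (CH2O)n, MeCN, 80 °C
Reagents that add atoms: paraformaldehyde (as formaldehyde), C=O
Why: Magnesium-mediated ortho-formylation of phenols (Casnati–Skattebøl reaction) delivers formaldehyde within the magnesium phenoxide chelate, so only C4a'', the single free position ortho to O1'', is attacked and the hydroxymethyl stage is oxidised in situ by a second formaldehyde through Oppenauer-type hydride transfer, all without acid that would harm the acetals.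

Step 8
Reactants: 16 3-[4-(benzyloxy)-2,6-bis(methoxymethoxy)phenyl]-6-ethoxy-2-hydroxy-4-(triisopropylsilyloxy)benzaldehyde; 3 1-ethynyl-4-(methoxymethoxy)benzene
Product: 18 1-{3-[4-(benzyloxy)-2,6-bis(methoxymethoxy)phenyl]-6-ethoxy-2-hydroxy-4-(triisopropylsilyloxy)phenyl}-3-[4-(methoxymethoxy)phenyl]prop-2-yn-1-ol (racemic at the carbinol), via lithium acetylide 17 (not isolated)
Conditions: 3 (2.5 equiv), n-BuLi (2.4 equiv), THF, −78 °C; then 16, −78 → 0 °C
Reagents that add atoms: none
Why: 1,2-Addition of a lithium acetylide to an aldehyde is reliable, one equivalent being spent on the phenol, and the new carbinol centre is formed without control because it is erased by oxidation in the next step.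

Step 9
Reactants: 18 1-{3-[4-(benzyloxy)-2,6-bis(methoxymethoxy)phenyl]-6-ethoxy-2-hydroxy-4-(triisopropylsilyloxy)phenyl}-3-[4-(methoxymethoxy)phenyl]prop-2-yn-1-ol
Product: 20 8-[4-(benzyloxy)-2,6-bis(methoxymethoxy)phenyl]-5-ethoxy-2-[4-(methoxymethoxy)phenyl]-7-(triisopropylsilyloxy)-4H-chromen-4-one, via alkynone 19 (not isolated)
Conditions: MnO2, CH2Cl2, 23 °C; filter; DMAP (20 mol%), DMF, 40 °C
Reagents that add atoms: none
Why: Manganese dioxide oxidises the benzylic–propargylic alcohol selectively to ynone 19, and nucleophilic amine catalysis then steers the ortho-hydroxyaryl ynone through conjugate addition–elimination to the 6-endo product, so that O1'', the only free hydroxyl beside the ketone, closes the pyranone (oxa-Michael cyclisation of an o-alkynoylphenol).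

Step 10
Reactants: 20 8-[4-(benzyloxy)-2,6-bis(methoxymethoxy)phenyl]-5-ethoxy-2-[4-(methoxymethoxy)phenyl]-7-(triisopropylsilyloxy)-4H-chromen-4-one
Product: 21 8-[4-(benzyloxy)-2,6-bis(methoxymethoxy)phenyl]-5-hydroxy-2-[4-(methoxymethoxy)phenyl]-7-(triisopropylsilyloxy)-4H-chromen-4-one
Conditions: MgI2·OEt2, toluene, 80 °C
Reagents that add atoms: none
Why: Chelation of magnesium between the C4'' carbonyl and the peri O5'' activates only this ether for SN2 attack of iodide on the ethyl group (chelation-assisted ether cleavage), which leaves the unchelated acetals, the silyl ether and the benzyl ether in place and removes, before C2 exists, the one group that could not be cleaved safely afterwards.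

Step 11
Reactants: 21 8-[4-(benzyloxy)-2,6-bis(methoxymethoxy)phenyl]-5-hydroxy-2-[4-(methoxymethoxy)phenyl]-7-(triisopropylsilyloxy)-4H-chromen-4-one
Product: 22 5-hydroxy-8-[4-hydroxy-2,6-bis(methoxymethoxy)phenyl]-2-[4-(methoxymethoxy)phenyl]-7-(triisopropylsilyloxy)-4H-chromen-4-one
Conditions: H2 (1 atm), 10% Pd/C, EtOAc, 23 °C
Reagents that add atoms: none
Why: Catalytic hydrogenolysis cleaves the benzyl aryl ether under neutral conditions at which the flavone C2''–C3'' double bond, the acetals and the silyl ether are inert, unmasking the future O1 as the only free hydroxyl on that ring.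

Step 12
Reactants: 22 5-hydroxy-8-[4-hydroxy-2,6-bis(methoxymethoxy)phenyl]-2-[4-(methoxymethoxy)phenyl]-7-(triisopropylsilyloxy)-4H-chromen-4-one
Product: 23 6-hydroxy-3-{5-hydroxy-2-[4-(methoxymethoxy)phenyl]-4-oxo-7-(triisopropylsilyloxy)-4H-chromen-8-yl}-2,4-bis(methoxymethoxy)benzaldehyde
Conditions: MgCl2, Et3N, (CH2O)n, MeCN, 80 °C
Reagents that add atoms: paraformaldehyde (as formaldehyde), C=O
Why: The same magnesium-mediated ortho-formylation now acts on the electron-rich phloroglucinol-type phenol, whose two ortho positions are equivalent by symmetry and whose para position is the biaryl carbon, whereas the flavone ring, with its chelated O5'' hydroxyl, its electron-poor character and the silyl group shielding C6'', should not compete.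

Step 13
Reactants: 23 6-hydroxy-3-{5-hydroxy-2-[4-(methoxymethoxy)phenyl]-4-oxo-7-(triisopropylsilyloxy)-4H-chromen-8-yl}-2,4-bis(methoxymethoxy)benzaldehyde
Product: 24 5-hydroxy-8-[4-hydroxy-3-(1-hydroxyprop-2-yn-1-yl)-2,6-bis(methoxymethoxy)phenyl]-2-[4-(methoxymethoxy)phenyl]-7-(triisopropylsilyloxy)-4H-chromen-4-one (racemic at the carbinol)
Conditions: HC≡CMgBr (4 equiv), THF, −20 → 0 °C
Reagents that add atoms: ethynylmagnesium bromide, C#C[Mg]Br
Why: Grignard addition of the alkynyl nucleophile is chemoselective because the formyl group held in a magnesium phenoxide chelate is far more electrophilic than the vinylogous ester carbonyl of the flavone, and the uncontrolled carbinol centre is removed by the following oxidation.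

Step 14
Reactants: 24 5-hydroxy-8-[4-hydroxy-3-(1-hydroxyprop-2-yn-1-yl)-2,6-bis(methoxymethoxy)phenyl]-2-[4-(methoxymethoxy)phenyl]-7-(triisopropylsilyloxy)-4H-chromen-4-one
Product: 26 5-hydroxy-8-[5,7-bis(methoxymethoxy)-4-oxo-4H-chromen-6-yl]-2-[4-(methoxymethoxy)phenyl]-7-(triisopropylsilyloxy)-4H-chromen-4-one, via terminal alkynone 25 (not isolated)
Conditions: MnO2, CH2Cl2, 23 °C; filter; DMAP (20 mol%), DMF, 23 °C
Reagents that add atoms: none
Why: Manganese dioxide oxidation gives terminal ynone 25, which undergoes amine-catalysed 6-endo oxa-Michael addition of the para oxygen (the only free hydroxyl on that ring, O5 being an acetal) to give the 2-unsubstituted chromone with the 6-aryl connectivity fixed.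

Step 15
Reactants: 26 5-hydroxy-8-[5,7-bis(methoxymethoxy)-4-oxo-4H-chromen-6-yl]-2-[4-(methoxymethoxy)phenyl]-7-(triisopropylsilyloxy)-4H-chromen-4-one; 27 [4-(methoxymethoxy)phenyl]boronic acid
Product: 28 (2S)-6-{5-hydroxy-2-[4-(methoxymethoxy)phenyl]-4-oxo-7-(triisopropylsilyloxy)-4H-chromen-8-yl}-5,7-bis(methoxymethoxy)-2-[4-(methoxymethoxy)phenyl]-2,3-dihydro-4H-chromen-4-one
Conditions: 27 (2 equiv), [RhCl(C2H4)2]2 (2.5 mol%), (1S,4S)-2,5-diphenylbicyclo[2.2.2]octa-2,5-diene (5.5 mol%), K3PO4 (aq), dioxane, 30 °C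
Reagents that add atoms: none
Why: Rhodium-catalysed asymmetric 1,4-addition of an arylboronic acid to a chromone (Hayashi–Miyaura reaction) sets C2, the diene-bound aryl-rhodium species inserting the C2–C3 double bond from the Re face of C2 to give the 2S configuration, with the ligand antipode chosen by analogy with its sense on cyclic enones and to be confirmed on 5,7-bis(methoxymethoxy)chromone, while the 2-aryl-substituted flavone half is inert to insertion.

Step 16
Reactants: 28 (2S)-6-{5-hydroxy-2-[4-(methoxymethoxy)phenyl]-4-oxo-7-(triisopropylsilyloxy)-4H-chromen-8-yl}-5,7-bis(methoxymethoxy)-2-[4-(methoxymethoxy)phenyl]-2,3-dihydro-4H-chromen-4-one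
Product: 30 (2S)-6-[5,7-dihydroxy-2-(4-hydroxyphenyl)-4-oxo-4H-chromen-8-yl]-5,7-dihydroxy-2-(4-hydroxyphenyl)-2,3-dihydro-4H-chromen-4-one, via desilylated flavanone 29 (not isolated)
Conditions: KHF2, MeOH/THF, 40 °C (polypropylene vessel); then HCl (to 2 M), 40 °C
Reagents that add atoms: none
Why: Bifluoride cleaves the aryl silyl ether through formation of the strong Si–F bond, and mild methanolic acid then removes the four acetals by transacetalisation to dimethoxymethane under conditions that should not open the flavanone to its chalcone, so the C2 configuration should be retained.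

Compound list
1 | 4-hydroxybenzaldehyde | O=Cc1ccc(O)cc1 | starting material
2 | 4-(methoxymethoxy)benzaldehyde | COCOc1ccc(C=O)cc1 | intermediate
3 | 1-ethynyl-4-(methoxymethoxy)benzene | C#Cc1ccc(OCOC)cc1 | intermediate
4 | methyl 2,4,6-trihydroxybenzoate | COC(=O)c1c(O)cc(O)cc1O | starting material
5 | methyl 4-(benzyloxy)-2,6-dihydroxybenzoate | COC(=O)c1c(O)cc(OCc2ccccc2)cc1O | intermediate
6 | methyl 4-(benzyloxy)-2,6-bis(methoxymethoxy)benzoate | COC(=O)c1c(OCOC)cc(OCc2ccccc2)cc1OCOC | intermediate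
7 | lithium 1-[4-(benzyloxy)-2,6-bis(methoxymethoxy)phenyl]-2,2-dibromoethenolate (formed in the flask) | [Li+].[O-]C(=C(Br)Br)c1c(OCOC)cc(OCc2ccccc2)cc1OCOC | intermediate
8 | lithium 2-[4-(benzyloxy)-2,6-bis(methoxymethoxy)phenyl]ethynolate (formed in the flask) | [Li+].[O-]C#Cc1c(OCOC)cc(OCc2ccccc2)cc1OCOC | intermediate
9 | [4-(benzyloxy)-2,6-bis(methoxymethoxy)phenyl]ethynyl triisopropylsilyl ether | CC(C)[Si](C(C)C)(C(C)C)OC#Cc1c(OCOC)cc(OCc2ccccc2)cc1OCOC | intermediate
10 | 3-ethoxycyclobut-2-en-1-one | CCOC1=CC(=O)C1 | starting material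
11 | 3-ethoxybuta-1,3-dien-1-one (ethoxyvinylketene, formed in the flask) | C=C(OCC)C=C=O | intermediate
12 | 2-[4-(benzyloxy)-2,6-bis(methoxymethoxy)phenyl]-4-(1-ethoxyethenyl)-3-(triisopropylsilyloxy)cyclobut-2-en-1-one (racemic, formed in the flask) | C=C(OCC)C1C(=O)C(c2c(OCOC)cc(OCc3ccccc3)cc2OCOC)=C1O[Si](C(C)C)(C(C)C)C(C)C | intermediate
13 | 2-[4-(benzyloxy)-2,6-bis(methoxymethoxy)phenyl]-5-ethoxy-3-(triisopropylsilyloxy)hexa-1,3,5-trien-1-one, C2 and C5 cis across C3=C4 (formed in the flask) | C=C(OCC)/C=C(\C(=C=O)c1c(OCOC)cc(OCc2ccccc2)cc1OCOC)O[Si](C(C)C)(C(C)C)C(C)C | intermediate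
14 | 2-[4-(benzyloxy)-2,6-bis(methoxymethoxy)phenyl]-5-ethoxy-3-(triisopropylsilyloxy)cyclohexa-2,4-dien-1-one (formed in the flask) | O=C1CC(OCC)=CC(O[Si](C(C)C)(C(C)C)C(C)C)=C1c1c(OCOC)cc(OCc2ccccc2)cc1OCOC | intermediate
15 | 2-[4-(benzyloxy)-2,6-bis(methoxymethoxy)phenyl]-5-ethoxy-3-(triisopropylsilyloxy)phenol | CCOc1cc(O)c(-c2c(OCOC)cc(OCc3ccccc3)cc2OCOC)c(O[Si](C(C)C)(C(C)C)C(C)C)c1 | intermediate
16 | 3-[4-(benzyloxy)-2,6-bis(methoxymethoxy)phenyl]-6-ethoxy-2-hydroxy-4-(triisopropylsilyloxy)benzaldehyde | CCOc1cc(O[Si](C(C)C)(C(C)C)C(C)C)c(-c2c(OCOC)cc(OCc3ccccc3)cc2OCOC)c(O)c1C=O | intermediate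
17 | lithium [4-(methoxymethoxy)phenyl]acetylide (formed in the flask) | [Li+].[C-]#Cc1ccc(OCOC)cc1 | intermediate
18 | 1-{3-[4-(benzyloxy)-2,6-bis(methoxymethoxy)phenyl]-6-ethoxy-2-hydroxy-4-(triisopropylsilyloxy)phenyl}-3-[4-(methoxymethoxy)phenyl]prop-2-yn-1-ol (racemic at the carbinol) | CCOc1cc(O[Si](C(C)C)(C(C)C)C(C)C)c(-c2c(OCOC)cc(OCc3ccccc3)cc2OCOC)c(O)c1C(O)C#Cc1ccc(OCOC)cc1 | intermediate
19 | 1-{3-[4-(benzyloxy)-2,6-bis(methoxymethoxy)phenyl]-6-ethoxy-2-hydroxy-4-(triisopropylsilyloxy)phenyl}-3-[4-(methoxymethoxy)phenyl]prop-2-yn-1-one (formed in the flask) | CCOc1cc(O[Si](C(C)C)(C(C)C)C(C)C)c(-c2c(OCOC)cc(OCc3ccccc3)cc2OCOC)c(O)c1C(=O)C#Cc1ccc(OCOC)cc1 | intermediate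
20 | 8-[4-(benzyloxy)-2,6-bis(methoxymethoxy)phenyl]-5-ethoxy-2-[4-(methoxymethoxy)phenyl]-7-(triisopropylsilyloxy)-4H-chromen-4-one | CCOc1cc(O[Si](C(C)C)(C(C)C)C(C)C)c(-c2c(OCOC)cc(OCc3ccccc3)cc2OCOC)c2oc(-c3ccc(OCOC)cc3)cc(=O)c12 | intermediate
21 | 8-[4-(benzyloxy)-2,6-bis(methoxymethoxy)phenyl]-5-hydroxy-2-[4-(methoxymethoxy)phenyl]-7-(triisopropylsilyloxy)-4H-chromen-4-one | Oc1cc(O[Si](C(C)C)(C(C)C)C(C)C)c(-c2c(OCOC)cc(OCc3ccccc3)cc2OCOC)c2oc(-c3ccc(OCOC)cc3)cc(=O)c12 | intermediate
22 | 5-hydroxy-8-[4-hydroxy-2,6-bis(methoxymethoxy)phenyl]-2-[4-(methoxymethoxy)phenyl]-7-(triisopropylsilyloxy)-4H-chromen-4-one | Oc1cc(OCOC)c(-c2c(O[Si](C(C)C)(C(C)C)C(C)C)cc(O)c3c(=O)cc(-c4ccc(OCOC)cc4)oc23)c(OCOC)c1 | intermediate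
23 | 6-hydroxy-3-{5-hydroxy-2-[4-(methoxymethoxy)phenyl]-4-oxo-7-(triisopropylsilyloxy)-4H-chromen-8-yl}-2,4-bis(methoxymethoxy)benzaldehyde | O=Cc1c(O)cc(OCOC)c(-c2c(O[Si](C(C)C)(C(C)C)C(C)C)cc(O)c3c(=O)cc(-c4ccc(OCOC)cc4)oc23)c1OCOC | intermediate
24 | 5-hydroxy-8-[4-hydroxy-3-(1-hydroxyprop-2-yn-1-yl)-2,6-bis(methoxymethoxy)phenyl]-2-[4-(methoxymethoxy)phenyl]-7-(triisopropylsilyloxy)-4H-chromen-4-one (racemic at the carbinol) | C#CC(O)c1c(O)cc(OCOC)c(-c2c(O[Si](C(C)C)(C(C)C)C(C)C)cc(O)c3c(=O)cc(-c4ccc(OCOC)cc4)oc23)c1OCOC | intermediate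
25 | 5-hydroxy-8-[4-hydroxy-2,6-bis(methoxymethoxy)-3-(prop-2-ynoyl)phenyl]-2-[4-(methoxymethoxy)phenyl]-7-(triisopropylsilyloxy)-4H-chromen-4-one (formed in the flask) | C#CC(=O)c1c(O)cc(OCOC)c(-c2c(O[Si](C(C)C)(C(C)C)C(C)C)cc(O)c3c(=O)cc(-c4ccc(OCOC)cc4)oc23)c1OCOC | intermediate
26 | 5-hydroxy-8-[5,7-bis(methoxymethoxy)-4-oxo-4H-chromen-6-yl]-2-[4-(methoxymethoxy)phenyl]-7-(triisopropylsilyloxy)-4H-chromen-4-one | O=c1ccoc2cc(OCOC)c(-c3c(O[Si](C(C)C)(C(C)C)C(C)C)cc(O)c4c(=O)cc(-c5ccc(OCOC)cc5)oc34)c(OCOC)c12 | intermediate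
27 | [4-(methoxymethoxy)phenyl]boronic acid | COCOc1ccc(B(O)O)cc1 | starting material
28 | (2S)-6-{5-hydroxy-2-[4-(methoxymethoxy)phenyl]-4-oxo-7-(triisopropylsilyloxy)-4H-chromen-8-yl}-5,7-bis(methoxymethoxy)-2-[4-(methoxymethoxy)phenyl]-2,3-dihydro-4H-chromen-4-one | O=C1C[C@@H](c2ccc(OCOC)cc2)Oc2cc(OCOC)c(-c3c(O[Si](C(C)C)(C(C)C)C(C)C)cc(O)c4c(=O)cc(-c5ccc(OCOC)cc5)oc34)c(OCOC)c21 | intermediate
29 | (2S)-6-{5,7-dihydroxy-2-[4-(methoxymethoxy)phenyl]-4-oxo-4H-chromen-8-yl}-5,7-bis(methoxymethoxy)-2-[4-(methoxymethoxy)phenyl]-2,3-dihydro-4H-chromen-4-one (formed in the flask) | O=C1C[C@@H](c2ccc(OCOC)cc2)Oc2cc(OCOC)c(-c3c(O)cc(O)c4c(=O)cc(-c5ccc(OCOC)cc5)oc34)c(OCOC)c21 | intermediate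
30 | (2S)-6-[5,7-dihydroxy-2-(4-hydroxyphenyl)-4-oxo-4H-chromen-8-yl]-5,7-dihydroxy-2-(4-hydroxyphenyl)-2,3-dihydro-4H-chromen-4-one (CNP0154104.1) | O=C1C[C@@H](c2ccc(O)cc2)Oc2cc(O)c(-c3c(O)cc(O)c4c(=O)cc(-c5ccc(O)cc5)oc34)c(O)c21 | target

Total step count: 16 steps. Longest linear sequence: 14 steps (4 → 30, steps 3 to 16); steps 1 and 2 supply alkyne 3 as a side branch.

Steps most likely to fail

1. Step 6 (benzannulation). The capture of the short-lived vinylketene at the doubly ortho-substituted, aryl-bearing alkyne carbon may be slower than ketene dimerisation, than acylation of the product phenol by further ketene, or than thermal migration of silicon from oxygen to carbon in the ynol ether at the temperature that ring opening of the cyclobutenone demands. The fallback sets out from 9, separates ketene generation from heating and comes back at 15. Commercial ethyl (E)-3-ethoxybut-2-enoate is saponified (KOH, aqueous EtOH) to (E)-3-ethoxybut-2-enoic acid F1, which oxalyl chloride converts into (E)-3-ethoxybut-2-enoyl chloride F2. Slow addition of Et3N to F2 and 9 in CH2Cl2 at 0 °C releases vinylketene 11 by 1,4-dehydrochlorination in the cold, where the ketene–ynol ether (2+2) cycloaddition can proceed without thermal stress on 9. Vinylcyclobutenone 12 is then isolated and rearranged in dilute toluene at 80 °C, with no free ketene present, by ring opening, six-electron electrocyclisation and tautomerisation to 15.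

2. Step 5 (ester homologation). Addition of dibromomethyllithium to the twisted, electron-rich and doubly ortho-substituted ester may stall, and excess amide or alkyllithium base may metalate the ring beside the acetals, so that conversion to the ynolate is incomplete. The fallback sets out from 6, reaches the same ynolate by oxidation of an acetylide and comes back at 9. Reduction with i-Bu2AlH gives [4-(benzyloxy)-2,6-bis(methoxymethoxy)phenyl]methanol F3, MnO2 oxidation gives 4-(benzyloxy)-2,6-bis(methoxymethoxy)benzaldehyde F4, and Ohira–Bestmann homologation gives 5-(benzyloxy)-2-ethynyl-1,3-bis(methoxymethoxy)benzene F5. Deprotonation with LiN(SiMe3)2 gives lithium [4-(benzyloxy)-2,6-bis(methoxymethoxy)phenyl]acetylide F6, which LiOOt-Bu oxidises to ynolate 8; O-silylation with TIPSOTf then gives 9.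

3. Step 15 (asymmetric arylation). Insertion of the electron-rich 5,7-dialkoxychromone into the aryl–rhodium bond may be slow enough for protodeboronation to consume the boronic acid, or the facial discrimination may be insufficient, so that conversion or enantiomeric purity falls short. The fallback sets out from 23, forms the O1–C2 bond instead of the C2–aryl bond and comes back at 28. Hydrozirconation of alkyne 3 with Cp2Zr(H)Cl gives chloro{(E)-2-[4-(methoxymethoxy)phenyl]ethenyl}zirconocene F7, and transmetalation with Me2Zn gives methyl{(E)-2-[4-(methoxymethoxy)phenyl]ethenyl}zinc F8. Addition of F8 to 23 (its two hydroxyls first masked with Me2Zn) gives 5-hydroxy-8-{4-hydroxy-3-[(E)-1-hydroxy-3-[4-(methoxymethoxy)phenyl]prop-2-en-1-yl]-2,6-bis(methoxymethoxy)phenyl}-2-[4-(methoxymethoxy)phenyl]-7-(triisopropylsilyloxy)-4H-chromen-4-one F9. MnO2 oxidation gives the 2'-hydroxychalcone 5-hydroxy-8-{4-hydroxy-2,6-bis(methoxymethoxy)-3-[(E)-3-[4-(methoxymethoxy)phenyl]prop-2-enoyl]phenyl}-2-[4-(methoxymethoxy)phenyl]-7-(triisopropylsilyloxy)-4H-chromen-4-one F10. An enantioselective intramolecular oxa-Michael addition catalysed by a bifunctional cinchona-alkaloid thiourea (9-amino-9-deoxy-epi-quinine 3,5-bis(trifluoromethyl)phenylthiourea or its quinidine-derived pseudoenantiomer, whichever adds the phenolic oxygen to the Si face of the β-carbon) then gives 28.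

Further compounds
F1 | step 6 | (E)-3-ethoxybut-2-enoic acid | CCO/C(C)=C/C(=O)O
F2 | step 6 | (E)-3-ethoxybut-2-enoyl chloride | CCO/C(C)=C/C(Cl)=O
F3 | step 5 | [4-(benzyloxy)-2,6-bis(methoxymethoxy)phenyl]methanol | OCc1c(OCOC)cc(OCc2ccccc2)cc1OCOC
F4 | step 5 | 4-(benzyloxy)-2,6-bis(methoxymethoxy)benzaldehyde | O=Cc1c(OCOC)cc(OCc2ccccc2)cc1OCOC
F5 | step 5 | 5-(benzyloxy)-2-ethynyl-1,3-bis(methoxymethoxy)benzene | C#Cc1c(OCOC)cc(OCc2ccccc2)cc1OCOC
F6 | step 5 | lithium [4-(benzyloxy)-2,6-bis(methoxymethoxy)phenyl]acetylide | [Li+].[C-]#Cc1c(OCOC)cc(OCc2ccccc2)cc1OCOC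
F7 | step 15 | chloro{(E)-2-[4-(methoxymethoxy)phenyl]ethenyl}zirconocene (two η5-cyclopentadienyl groups on zirconium) | COCOc1ccc(/C=C/[Zr](Cl)(C2C=CC=C2)C2C=CC=C2)cc1
F8 | step 15 | methyl{(E)-2-[4-(methoxymethoxy)phenyl]ethenyl}zinc | COCOc1ccc(/C=C/[Zn]C)cc1
F9 | step 15 | 5-hydroxy-8-{4-hydroxy-3-[(E)-1-hydroxy-3-[4-(methoxymethoxy)phenyl]prop-2-en-1-yl]-2,6-bis(methoxymethoxy)phenyl}-2-[4-(methoxymethoxy)phenyl]-7-(triisopropylsilyloxy)-4H-chromen-4-one (racemic at the carbinol) | OC(/C=C/c1ccc(OCOC)cc1)c1c(O)cc(OCOC)c(-c2c(O[Si](C(C)C)(C(C)C)C(C)C)cc(O)c3c(=O)cc(-c4ccc(OCOC)cc4)oc23)c1OCOC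
F10 | step 15 | 5-hydroxy-8-{4-hydroxy-2,6-bis(methoxymethoxy)-3-[(E)-3-[4-(methoxymethoxy)phenyl]prop-2-enoyl]phenyl}-2-[4-(methoxymethoxy)phenyl]-7-(triisopropylsilyloxy)-4H-chromen-4-one | O=C(/C=C/c1ccc(OCOC)cc1)c1c(O)cc(OCOC)c(-c2c(O[Si](C(C)C)(C(C)C)C(C)C)cc(O)c3c(=O)cc(-c4ccc(OCOC)cc4)oc23)c1OCOC
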